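## Structural features

The target is a C40 xanthophyll: two trimethylcyclohexane rings joined by an all-E octaene chain (C7 to C9') that carries methyl groups at C9, C13, C13' and C9'. The left ring is saturated and holds a secondary hydroxyl at C3 and two tertiary hydroxyls on the adjacent, fully substituted carbons C5 and C6; these two are cis to each other and both anti to O3, and C6 also carries the chain next to the gem-dimethyl carbon C1. The right ring is fused through C5'–C6' to a 2,5-dihydrofuran (oxygen bridging C5' and C8', ring alkene C6'=C7'), so C8' is a doubly allylic ether carbon. Of the six stereocentres, C5 and C6 are contiguous and 1,3-related to C3, C3' and C5' are 1,3-related, and C8' stands alone across the ring oxygen with no neighbouring centre to steer it. Fragile are the polyene (light, oxygen, hindered Z isomers), the tertiary allylic C6 hydroxyl and the C8'–O bond; both of the latter ionise in acid to the same kind of polyenyl cation, so acid must be kept away once the chain is long. The real difficulty is the ditertiary cis-diol in a ring crowded by four methyl groups, with a fixed relationship to C3; C8' comes second. The key step uses the fact that C5 and C6 are both carbinol carbons standing 1,6 to each other along C6–C1–C2–C3–C4–C5: as two carbonyl groups they can be joined by ketyl coupling, and the metal bridging the two oxygens gives the cis-diol. The same diol with its C7=C8 vinyl group is also a latent dihydrofuran (O5 to C8), so one ring synthesis can serve both ends.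

## Logic of the disconnections

**31 to 30.** Only the O–Si bonds at C3 and C3' are cut. Leaving the silyl ethers on until the end keeps every intermediate lipophilic and lets the last step be a fluoride treatment instead of an acid one. The demand is that the final reagent is basic, because the C6 carbinol and the C8' ether do not survive acid.

**30 to 27 and 23.** The C11'=C12' double bond is cut. This divides the molecule into a C25 aldehyde and a C15 phosphonium salt and places the junction at a disubstituted alkene whose hindered Z isomer equilibrates thermally. The forward step needs an ylide that carries a ring oxygen at its γ-carbon to survive long enough to react, and it must run without acid.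

**27 to 18 and 24.** The C11=C12 double bond is cut. 24 is symmetrical, so the same kind of olefination serves twice and all the central chain comes from one bought compound. The demand is mono-olefination of a dialdehyde and tolerance of two free tertiary hydroxyls.

**23 to 21, 20, 19 and 16.** First the C11'–P bond, then the O–C8' bond of the dihydrofuran is cut, with the ring oxygen returned to C5' and a hydroxyl placed on C6'. This turns the furanoid half into the triol-type unit 19, so both end groups descend from 16 and no second ring synthesis is needed. The forward closure must ionise C6–O and nothing else (hence the acetate on C11). It creates C8 without a neighbouring control element, so the facial preference of the ring closure has to be backed by a chromatographic purification at this stage.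

**18 to 16, 15, then 12 and 13.** The C11–P bond and the C7=C8 double bond are cut. 13 supplies C8–C11 with the C9 methyl in one operation. The demand is E geometry at C7=C8 and C9=C10 and a base mild enough for the free α,β-dihydroxy aldehyde 12.

**12 to 11 and 10.** Only the oxidation level of C7 changes. The ester of 10 is the group that makes the key step possible, so it is adjusted afterwards. The demand is an oxidant that does not cleave the glycol.

**10 to 9 (key).** The C5–C6 ring bond is cut and both carbinols become carbonyl groups. The gain is large: a ring with three stereocentres becomes an open chain with one. The forward step must form the bond reductively, give the cis-diol, and place it anti to O3.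

**9 to 7.** The two carbonyl groups are rejoined as a C5=C6 double bond. This returns the chain to a ring in which C3 is the only stereocentre. The demand is oxidative cleavage of a tetrasubstituted alkene under neutral conditions.

**7 to 6 and 4.** The C6–C7 bond is cut (the carboxyl carbon leaves as CO), then the enol C–O bond. The ketone of 4 has a single α-hydrogen, so the position of the double bond is not in question.

**4 to 3, 2 and 1.** The O–Si bond and two C–H bonds are cut. The only stereocentre that persists, C3, is traced to two reductions of an achiral bought dione. The demand is one enantioselective reduction and one diastereoselective reduction.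

## Other disconnections considered

**Alternative 1:** The cut is at the furanoid ring. It is taken back first to the 5',6'-epoxide A1 (the ring oxygen returned from C8' to C6') and then to the C5'=C6' alkene of the tetrol A2, which carries the finished triol end and a plain 3-hydroxy-β end. Forward, zeaxanthin epoxidase, a flavin monooxygenase needing oxygen and a reduced nicotinamide cofactor, would add one oxygen across C5'=C6' of A2 anti to the C3' hydroxyl to give A1. Dilute acid would then move that oxygen to C8'.
- In its favour: the face is chosen by the enzyme and not by the substrate; the oxidation comes last, so the right-hand C15 unit needs no oxygenation chemistry.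
- Where it is the better plan: step count for the furanoid half, which becomes two steps from a C40 compound against four from 16 here.
- Against it here: the enzyme is membrane-bound and works on a substrate embedded in lipid and protein. Whether it accepts the water-insoluble A2 with its polar triol end, and does so on a preparative scale, is open.
- Against it here: the acid step then falls on the full polyene with the triol end present, whose C6 hydroxyl ionises under the same conditions.
- Comparison: it is the equal of the chosen plan at C8', since A1 and 19 pass through the same C6-centred cation and neither controls that centre with certainty. The chosen plan meets the problem on a C15 acetate, where material of the wrong C8 configuration can be separated and re-equilibrated, and not on the final compound.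
- Comparison: it does not address the triol ring, so it complements step 7 and does not replace it.

**Alternative 2:** The cut is the O–C8' bond, taken back to the allenic diol A4 and not to a 5,6-diol. Forward, AuCl3 (trivalent gold) or AgNO3 (monovalent silver) would activate the C7'=C8' bond of the allene; the tertiary C5' hydroxyl would add to C8' in a 5-endo closure and protodemetallation would give A3.
- Where it is the better plan: the oxygen can only close in the plane of C1'–C6'–C5', so the configuration of C8' follows from the sense of the allene axis alone. C8' would be set stereospecifically, which the chosen plan does not achieve.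
- Against it here: working the geometry through, 8'R corresponds to the (6'S) axis, the opposite of the axis in the natural allenic end groups. A4 would therefore need an SN2' hydride delivery of defined and less usual facial sense, preceded by a face-selective oxidation of the ring.
- Against it here: the Lewis-acidic metal can ionise the doubly allylic C8'–O bond of A3 or isomerise the allene, and the right half would share nothing with the left half beyond the enol triflate.
- Comparison: both plans make the same bond, one by concerted addition to a π complex and one through a cation. The alternative is equal in mildness, better in stereocontrol at C8', and clearly longer.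

**Alternative 3:** The cut is the pair of C–O bonds at C5 and C6, taken back to the tetrasubstituted alkene of the cyclogeranyl pivalate A6, which has the opposite configuration at C3. Forward, OsO4·TMEDA, hydrogen-bonded to the homoallylic C3 hydroxyl, would add across C5=C6 on the face of that hydroxyl to give A5. C3 would then be inverted (Mitsunobu reaction or oxidation and reduction).
- Where it is the better plan: the ring is never opened, and the cis relationship is guaranteed by a concerted suprafacial addition and does not rest on a chelate. C7 is already at the alcohol level, which saves the ester reduction.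
- Against it here: a full equivalent of osmium tetroxide is needed. A homoallylic directing effect onto an alkene flanked by a gem-dimethyl group is uncertain in reach and rate.
- Against it here: the route must start in the C3-epimeric series and later invert a secondary carbinol beside a free tertiary diol, with the protecting-group changes this requires.
- Comparison: in step count the two are about equal (osmylation and inversion against ozonolysis, coupling and reduction). The alternative is the better on certainty of the cis-diol; the chosen plan is the better on reagents and on using the natural C3 series throughout.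

Key step: step 7

Assumption: C3 and C3' are carried as tert-butyldimethylsilyl ethers and the carotenoid locants (C1–C20, primed for the furanoid half) are used for all intermediates. Rederived descriptors are 3S,5R,6S and 3'S,5'R,8'R; the changes from 4R (3 to 7) to 5S (9) and 4S (10) are ranking changes only, and no centre is inverted.

## Route

Step 1
Reactants: 1 ketoisophorone (2,6,6-trimethylcyclohex-2-ene-1,4-dione)
Product: 2 (6R)-2,2,6-trimethylcyclohexane-1,4-dione
Conditions: ene-reductase OYE2 (old yellow enzyme 2), NADP+ (cat.), glucose dehydrogenase, D-glucose, phosphate buffer pH 7, 30 °C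
Reagents that add atoms: none
Why: Enzymatic asymmetric conjugate reduction: the flavin enzyme adds hydride and a proton across the activated C=C from opposite faces and its pocket should set the methyl-bearing centre as R; prompt extraction at neutral pH guards this enolisable centre.

Step 2
Reactants: 2 (6R)-2,2,6-trimethylcyclohexane-1,4-dione
Product: 3 (4R,6R)-4-hydroxy-2,2,6-trimethylcyclohexan-1-one
Conditions: H2 (5 bar), Raney Ni, MeOH, 25 °C; crystallisation
Reagents that add atoms: none
Why: Heterogeneous ketone hydrogenation; only the unhindered C4 carbonyl reacts, and hydrogen should arrive on the face away from the axial C2 methyl of the chair that keeps the C6 methyl equatorial, giving the axial, trans alcohol (4R). Crystallisation secures diastereomeric purity.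

Step 3
Reactants: 3 (4R,6R)-4-hydroxy-2,2,6-trimethylcyclohexan-1-one
Product: 4 (4R,6R)-4-[(tert-butyldimethylsilyl)oxy]-2,2,6-trimethylcyclohexan-1-one
Conditions: TBSCl, imidazole, DMF, 40 °C
Reagents that add atoms: tert-butyldimethylsilyl chloride, CC(C)(C)[Si](C)(C)Cl
Why: Standard silylation of a secondary alcohol; the bulky, non-coordinating silyl ether is chosen for step 7 and should survive every step up to the final fluoride treatment.

Step 4
Reactants: 4 (4R,6R)-4-[(tert-butyldimethylsilyl)oxy]-2,2,6-trimethylcyclohexan-1-one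
Product: 6 (4R)-4-[(tert-butyldimethylsilyl)oxy]-2,6,6-trimethylcyclohex-1-en-1-yl trifluoromethanesulfonate, via potassium enolate 5 (not isolated)
Conditions: KN(SiMe3)2, THF, −78 → 0 °C; then PhNTf2, −78 °C → rt
Reagents that add atoms: N-phenylbis(trifluoromethanesulfonimide), O=S(=O)(N(c1ccccc1)S(=O)(=O)C(F)(F)F)C(F)(F)F
Why: Enol triflate formation; the ketone has a single α-hydrogen, so one enolate forms and is O-sulfonylated. The C6 centre, having relayed its chirality to C4 in step 2, is deliberately erased, and the γ-silyloxy group cannot β-eliminate.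

Step 5
Reactants: 6 (4R)-4-[(tert-butyldimethylsilyl)oxy]-2,6,6-trimethylcyclohex-1-en-1-yl trifluoromethanesulfonate
Product: 7 methyl (4R)-4-[(tert-butyldimethylsilyl)oxy]-2,6,6-trimethylcyclohex-1-ene-1-carboxylate
Conditions: CO (1 atm), Pd(OAc)2 (5 mol %), PPh3 (10 mol %), Et3N, MeOH/DMF, 60 °C
Reagents that add atoms: carbon monoxide, [C-]#[O+]; methanol, CO
Why: Palladium-catalysed alkoxycarbonylation of an enol triflate: oxidative addition to zerovalent palladium (formed from Pd(OAc)2 and PPh3), CO insertion and methanolysis of the acyl–palladium; the triflate fixes the position of the double bond.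

Step 6
Reactants: 7 methyl (4R)-4-[(tert-butyldimethylsilyl)oxy]-2,6,6-trimethylcyclohex-1-ene-1-carboxylate
Product: 9 methyl (5S)-5-[(tert-butyldimethylsilyl)oxy]-3,3-dimethyl-2,7-dioxooctanoate, via methoxy hydroperoxide 8 (not isolated)
Conditions: O3, CH2Cl2/MeOH, −78 °C; then Me2S, −78 °C → rt; crude product used at once
Reagents that add atoms: ozone, [O-][O+]=O
Why: Ozonolysis; the tetrasubstituted alkene is twisted out of conjugation with the ester and stays reactive towards ozone, the carbonyl oxide on the alkyl-substituted C5 is trapped by methanol as 8, and Me2S reduces 8 to the ketone. The neutral work-up and immediate use are the handling improvement for 9, which is a β-silyloxy ketone and an aldol-prone 1,6-diketone; C3 is untouched.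

Step 7
Reactants: 9 methyl (5S)-5-[(tert-butyldimethylsilyl)oxy]-3,3-dimethyl-2,7-dioxooctanoate
Product: 10 methyl (1S,2R,4S)-4-[(tert-butyldimethylsilyl)oxy]-1,2-dihydroxy-2,6,6-trimethylcyclohexane-1-carboxylate
Conditions: SmI2 (2.5 equiv), THF, slow addition of 9 (final 0.01 M), −78 → −20 °C; aq. NH4Cl
Reagents that add atoms: none
Why: SmI2 (divalent samarium) reduces the α-keto ester carbonyl, by far the easiest group to reduce in 9, to a ketyl held in a five-membered chelate with the ester carbonyl on trivalent samarium; the ketyl carbon C6 adds to the metal-activated C5 ketone, a second electron gives the cyclic samarium diolate, and NH4Cl hydrolyses it to 10 (if the second electron arrives first, the samarium enediolate adds to C5 in an aldol sense and forms the same bond). The closest known reaction type is the SmI2-mediated intramolecular pinacol coupling of 1,6-dicarbonyl compounds, keto esters included, to cis-cyclohexane-1,2-diols. The ring closes in the 6-exo-trig mode (C6 onto the C5 carbonyl carbon, oxygen outside the ring), helped by the gem-dimethyl group at C1 (Thorpe–Ingold effect). The cis relationship of the new carbinols C5 and C6 is controlled by the single trivalent samarium that bridges both oxygens in the transition state. Their relationship to C3 is controlled by a chair in which the silyloxy group and the C5 methyl are equatorial; the other chair would place the C5 methyl syn-diaxial to the axial C1 methyl, so both new hydroxyls should end up anti to O3. The step needs chemoselective ketyl formation (without a strongly donating additive only the α-keto ester is reduced), closure faster than protonation (no proton source before the quench) and faster than intermolecular coupling (slow addition, high dilution); the non-coordinating silyl ether keeps O3 off the metal, which would otherwise draw O5 to the wrong face.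

Step 8
Reactants: 10 methyl (1S,2R,4S)-4-[(tert-butyldimethylsilyl)oxy]-1,2-dihydroxy-2,6,6-trimethylcyclohexane-1-carboxylate
Product: 11 (1R,2R,4S)-4-[(tert-butyldimethylsilyl)oxy]-1-(hydroxymethyl)-2,6,6-trimethylcyclohexane-1,2-diol
Conditions: LiAlH4, THF, 0 → 60 °C; aq. NaOH work-up
Reagents that add atoms: none
Why: LiAlH4 reduction of an ester to the primary alcohol; the neighbouring alkoxyaluminate should deliver hydride to the very hindered ester, and the silyl ether and the tertiary carbinols are inert.

Step 9
Reactants: 11 (1R,2R,4S)-4-[(tert-butyldimethylsilyl)oxy]-1-(hydroxymethyl)-2,6,6-trimethylcyclohexane-1,2-diol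
Product: 12 (1S,2R,4S)-4-[(tert-butyldimethylsilyl)oxy]-1,2-dihydroxy-2,6,6-trimethylcyclohexane-1-carbaldehyde
Conditions: (COCl)2, DMSO, CH2Cl2, −78 °C; then Et3N, −78 → −30 °C
Reagents that add atoms: none
Why: Swern oxidation acts only on the primary alcohol (tertiary carbinols cannot be oxidised and no glycol-cleaving oxidant is used). The aldehyde has no α-hydrogen and is taken on at once, because a free α,β-dihydroxy aldehyde is prone to α-ketol and retro-aldol reactions.

Step 10
Reactants: 12 (1S,2R,4S)-4-[(tert-butyldimethylsilyl)oxy]-1,2-dihydroxy-2,6,6-trimethylcyclohexane-1-carbaldehyde; 13 ethyl (2E)-4-(diethoxyphosphoryl)-3-methylbut-2-enoate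
Product: 15 ethyl (2E,4E)-5-[(1S,2R,4S)-4-[(tert-butyldimethylsilyl)oxy]-1,2-dihydroxy-2,6,6-trimethylcyclohexyl]-3-methylpenta-2,4-dienoate, via lithium phosphonate carbanion 14 (not isolated)
Conditions: 13, LiN(SiMe3)2, THF/DMPU, −78 °C; then 12, −78 → 0 °C
Reagents that add atoms: none
Why: Horner–Wadsworth–Emmons olefination with the vinylogous phosphonoacetate anion forms C7=C8 with E geometry and brings in C8–C11 with the C9 methyl in one step. The stabilised anion is too weakly basic to deprotonate the tertiary hydroxyls, and chromatography secures the 9E geometry.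

Step 11
Reactants: 15 ethyl (2E,4E)-5-[(1S,2R,4S)-4-[(tert-butyldimethylsilyl)oxy]-1,2-dihydroxy-2,6,6-trimethylcyclohexyl]-3-methylpenta-2,4-dienoate
Product: 16 (1S,2R,4S)-4-[(tert-butyldimethylsilyl)oxy]-1-[(1E,3E)-5-hydroxy-3-methylpenta-1,3-dien-1-yl]-2,6,6-trimethylcyclohexane-1,2-diol
Conditions: i-Bu2AlH (DIBAL-H, excess), CH2Cl2, −78 → −30 °C; aq. KNaC4H4O6
Reagents that add atoms: none
Why: 1,2-Reduction of the dienoate to the primary allylic alcohol leaves the diene untouched; extra hydride is consumed by the two free hydroxyls.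

Step 12
Reactants: 16 (1S,2R,4S)-4-[(tert-butyldimethylsilyl)oxy]-1-[(1E,3E)-5-hydroxy-3-methylpenta-1,3-dien-1-yl]-2,6,6-trimethylcyclohexane-1,2-diol
Product: 18 {(2E,4E)-5-[(1S,2R,4S)-4-[(tert-butyldimethylsilyl)oxy]-1,2-dihydroxy-2,6,6-trimethylcyclohexyl]-3-methylpenta-2,4-dien-1-yl}triphenylphosphonium bromide, via allylic bromide 17 (not isolated)
Conditions: CBr4, PPh3, 2,6-lutidine, CH2Cl2, −20 °C; then PPh3, 25 °C
Reagents that add atoms: carbon tetrabromide, BrC(Br)(Br)Br; triphenylphosphine, c1ccc(cc1)P(c1ccccc1)c1ccccc1
Why: Appel bromination converts only the primary allylic alcohol (the tertiary ones are too hindered), and triphenylphosphine displaces the bromide at the primary carbon (SN2). These neutral conditions replace the usual PPh3·HBr method, whose acid would ionise the C6 hydroxyl.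

Step 13
Reactants: 16 (1S,2R,4S)-4-[(tert-butyldimethylsilyl)oxy]-1-[(1E,3E)-5-hydroxy-3-methylpenta-1,3-dien-1-yl]-2,6,6-trimethylcyclohexane-1,2-diol
Product: 19 (2E,4E)-5-[(1S,2R,4S)-4-[(tert-butyldimethylsilyl)oxy]-1,2-dihydroxy-2,6,6-trimethylcyclohexyl]-3-methylpenta-2,4-dien-1-yl acetate
Conditions: Ac2O, pyridine, CH2Cl2, 0 °C
Reagents that add atoms: acetic anhydride, CC(=O)OC(C)=O
Why: Acetylation of the primary hydroxyl only (tertiary alcohols do not react without a nucleophilic catalyst); the ester keeps C11–O from ionising or forming ethers in the acid step that follows.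

Step 14
Reactants: 19 (2E,4E)-5-[(1S,2R,4S)-4-[(tert-butyldimethylsilyl)oxy]-1,2-dihydroxy-2,6,6-trimethylcyclohexyl]-3-methylpenta-2,4-dien-1-yl acetate
Product: 20 (2E)-3-[(2R,6S,7aR)-6-[(tert-butyldimethylsilyl)oxy]-4,4,7a-trimethyl-2,4,5,6,7,7a-hexahydro-1-benzofuran-2-yl]but-2-en-1-yl acetate
Conditions: camphorsulfonic acid (5 mol %), CH2Cl2, 0 °C; Et3N quench; chromatography
Reagents that add atoms: none
Why: Acid ionises the tertiary, dienyl-stabilised C6 hydroxyl and the neighbouring O5 closes onto C8 of the cation (dehydrative allylic etherification, through the same cation by which 5,6-epoxy and 5,6-dihydroxy carotenoid end groups give furanoid oxides); the gem-dimethyl group holds C8 on the C5 side, C5 keeps its configuration because its C–O bond is not touched, and C9=C10 stays E. C8 is created without a neighbouring control element: O5 is cis to the departing water and so lies on the same face of the dienyl unit, and closure on that face of the s-cis (7E) cation places C9 trans to the C5 methyl (8R), so a bias towards 20 is expected but not assured; chromatography removes material of the opposite C8 configuration, which the same acid can re-equilibrate through the cation.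

Step 15
Reactants: 20 (2E)-3-[(2R,6S,7aR)-6-[(tert-butyldimethylsilyl)oxy]-4,4,7a-trimethyl-2,4,5,6,7,7a-hexahydro-1-benzofuran-2-yl]but-2-en-1-yl acetate
Product: 21 (2E)-3-[(2R,6S,7aR)-6-[(tert-butyldimethylsilyl)oxy]-4,4,7a-trimethyl-2,4,5,6,7,7a-hexahydro-1-benzofuran-2-yl]but-2-en-1-ol
Conditions: K2CO3, MeOH, 0 °C
Reagents that add atoms: none
Why: Base-catalysed transesterification removes the acetate; the doubly allylic ether and the silyl ether are stable to K2CO3 in methanol.

Step 16
Reactants: 21 (2E)-3-[(2R,6S,7aR)-6-[(tert-butyldimethylsilyl)oxy]-4,4,7a-trimethyl-2,4,5,6,7,7a-hexahydro-1-benzofuran-2-yl]but-2-en-1-ol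
Product: 23 {(2E)-3-[(2R,6S,7aR)-6-[(tert-butyldimethylsilyl)oxy]-4,4,7a-trimethyl-2,4,5,6,7,7a-hexahydro-1-benzofuran-2-yl]but-2-en-1-yl}triphenylphosphonium bromide, via allylic bromide 22 (not isolated)
Conditions: CBr4, PPh3, 2,6-lutidine, CH2Cl2, −20 °C; then PPh3, 25 °C
Reagents that add atoms: carbon tetrabromide, BrC(Br)(Br)Br; triphenylphosphine, c1ccc(cc1)P(c1ccccc1)c1ccccc1
Why: Same Appel and SN2 sequence as in step 12; 2,6-lutidine keeps the medium free of HBr, which would re-ionise the C8–O bond and scramble C8.

Step 17
Reactants: 18 {(2E,4E)-5-[(1S,2R,4S)-4-[(tert-butyldimethylsilyl)oxy]-1,2-dihydroxy-2,6,6-trimethylcyclohexyl]-3-methylpenta-2,4-dien-1-yl}triphenylphosphonium bromide; 24 (2E,4E,6E)-2,7-dimethylocta-2,4,6-trienedial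
Product: 27 (3S,5R,6S)-3-[(tert-butyldimethylsilyl)oxy]-5,6-dihydroxy-5,6-dihydro-12'-apo-β-caroten-12'-al (all-E), via ylide 25 (not isolated), via 11Z isomer 26 (not isolated)
Conditions: 24 (3 equiv), NaOMe, CH2Cl2/MeOH, 0 °C → rt; then EtOAc, 70 °C, dark
Reagents that add atoms: none
Why: Wittig reaction of the allylic ylide with one aldehyde group of 24, used in excess to suppress double olefination, forms C11=C12. The free tertiary hydroxyls are tolerated under NaOMe, and the sterically hindered 11Z isomer should revert to the all-E chain on warming.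

Step 18
Reactants: 27 (3S,5R,6S)-3-[(tert-butyldimethylsilyl)oxy]-5,6-dihydroxy-5,6-dihydro-12'-apo-β-caroten-12'-al; 23 {(2E)-3-[(2R,6S,7aR)-6-[(tert-butyldimethylsilyl)oxy]-4,4,7a-trimethyl-2,4,5,6,7,7a-hexahydro-1-benzofuran-2-yl]but-2-en-1-yl}triphenylphosphonium bromide
Product: 30 (3S,5R,6S,3'S,5'R,8'R)-3,3'-bis[(tert-butyldimethylsilyl)oxy]-5',8'-epoxy-5,6,5',8'-tetrahydro-β,β-carotene-5,6-diol (all-E), via ylide 28 (not isolated), via 11'Z isomer 29 (not isolated)
Conditions: NaOMe, CH2Cl2/MeOH, 0 °C → rt; then EtOAc, 70 °C, dark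
Reagents that add atoms: none
Why: Second Wittig reaction, forming C11'=C12'; the ylide is a γ-alkoxy allylic ylide of the kind formed from the C5 acetal Wittig salts of polyene synthesis and is generated in the presence of the aldehyde so that it is trapped at once. No acid is present, so C8' and the C6 carbinol are safe, and the hindered 11'Z isomer is equilibrated thermally.

Step 19
Reactants: 30 (3S,5R,6S,3'S,5'R,8'R)-3,3'-bis[(tert-butyldimethylsilyl)oxy]-5',8'-epoxy-5,6,5',8'-tetrahydro-β,β-carotene-5,6-diol
Product: 31 (3S,5R,6S,3'S,5'R,8'R)-5',8'-epoxy-5,6,5',8'-tetrahydro-β,β-carotene-3,5,6,3'-tetrol (CNP0210286.4)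
Conditions: Bu4NF, THF, 0 °C → rt, dark
Reagents that add atoms: none
Why: Fluoride cleaves both secondary silyl ethers (formation of the strong Si–F bond); the basic medium leaves the tertiary allylic C6 hydroxyl, the C8' ether and the polyene untouched, and no stereocentre is involved.

## Compound list

1 | ketoisophorone (2,6,6-trimethylcyclohex-2-ene-1,4-dione) | CC1=CC(=O)CC(C)(C)C1=O | starting material
2 | (6R)-2,2,6-trimethylcyclohexane-1,4-dione | O=C1C(C)(C)CC(=O)C[C@H]1C | intermediate
3 | (4R,6R)-4-hydroxy-2,2,6-trimethylcyclohexan-1-one | O=C1C(C)(C)C[C@H](O)C[C@H]1C | intermediate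
4 | (4R,6R)-4-[(tert-butyldimethylsilyl)oxy]-2,2,6-trimethylcyclohexan-1-one | O=C1C(C)(C)C[C@H](O[Si](C)(C)C(C)(C)C)C[C@H]1C | intermediate
5 | potassium (4R)-4-[(tert-butyldimethylsilyl)oxy]-2,6,6-trimethylcyclohex-1-en-1-olate | [K+].[O-]C1=C(C)C[C@@H](O[Si](C)(C)C(C)(C)C)CC1(C)C | intermediate (not isolated)
6 | (4R)-4-[(tert-butyldimethylsilyl)oxy]-2,6,6-trimethylcyclohex-1-en-1-yl trifluoromethanesulfonate | O=S(=O)(OC1=C(C)C[C@@H](O[Si](C)(C)C(C)(C)C)CC1(C)C)C(F)(F)F | intermediate
7 | methyl (4R)-4-[(tert-butyldimethylsilyl)oxy]-2,6,6-trimethylcyclohex-1-ene-1-carboxylate | COC(=O)C1=C(C)C[C@@H](O[Si](C)(C)C(C)(C)C)CC1(C)C | intermediate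
8 | methyl (5S)-5-[(tert-butyldimethylsilyl)oxy]-7-hydroperoxy-7-methoxy-3,3-dimethyl-2-oxooctanoate (both configurations at C7) | COC(=O)C(=O)C(C)(C)C[C@H](O[Si](C)(C)C(C)(C)C)CC(C)(OC)OO | intermediate (not isolated)
9 | methyl (5S)-5-[(tert-butyldimethylsilyl)oxy]-3,3-dimethyl-2,7-dioxooctanoate | COC(=O)C(=O)C(C)(C)C[C@H](O[Si](C)(C)C(C)(C)C)CC(C)=O | intermediate
10 | methyl (1S,2R,4S)-4-[(tert-butyldimethylsilyl)oxy]-1,2-dihydroxy-2,6,6-trimethylcyclohexane-1-carboxylate | COC(=O)[C@]1(O)C(C)(C)C[C@H](O[Si](C)(C)C(C)(C)C)C[C@@]1(C)O | intermediate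
11 | (1R,2R,4S)-4-[(tert-butyldimethylsilyl)oxy]-1-(hydroxymethyl)-2,6,6-trimethylcyclohexane-1,2-diol | OC[C@]1(O)C(C)(C)C[C@H](O[Si](C)(C)C(C)(C)C)C[C@@]1(C)O | intermediate
12 | (1S,2R,4S)-4-[(tert-butyldimethylsilyl)oxy]-1,2-dihydroxy-2,6,6-trimethylcyclohexane-1-carbaldehyde | O=C[C@]1(O)C(C)(C)C[C@H](O[Si](C)(C)C(C)(C)C)C[C@@]1(C)O | intermediate
13 | ethyl (2E)-4-(diethoxyphosphoryl)-3-methylbut-2-enoate | CCOC(=O)/C=C(\C)CP(=O)(OCC)OCC | starting material
14 | lithium salt of the C4 carbanion of 13 | [Li+].CCOC(=O)/C=C(\C)[CH-]P(=O)(OCC)OCC | intermediate (not isolated)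
15 | ethyl (2E,4E)-5-[(1S,2R,4S)-4-[(tert-butyldimethylsilyl)oxy]-1,2-dihydroxy-2,6,6-trimethylcyclohexyl]-3-methylpenta-2,4-dienoate | CCOC(=O)/C=C(\C)/C=C/[C@]1(O)C(C)(C)C[C@H](O[Si](C)(C)C(C)(C)C)C[C@@]1(C)O | intermediate
16 | (1S,2R,4S)-4-[(tert-butyldimethylsilyl)oxy]-1-[(1E,3E)-5-hydroxy-3-methylpenta-1,3-dien-1-yl]-2,6,6-trimethylcyclohexane-1,2-diol | OC/C=C(\C)/C=C/[C@]1(O)C(C)(C)C[C@H](O[Si](C)(C)C(C)(C)C)C[C@@]1(C)O | intermediate
17 | (1S,2R,4S)-1-[(1E,3E)-5-bromo-3-methylpenta-1,3-dien-1-yl]-4-[(tert-butyldimethylsilyl)oxy]-2,6,6-trimethylcyclohexane-1,2-diol | BrC/C=C(\C)/C=C/[C@]1(O)C(C)(C)C[C@H](O[Si](C)(C)C(C)(C)C)C[C@@]1(C)O | intermediate (not isolated)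
18 | {(2E,4E)-5-[(1S,2R,4S)-4-[(tert-butyldimethylsilyl)oxy]-1,2-dihydroxy-2,6,6-trimethylcyclohexyl]-3-methylpenta-2,4-dien-1-yl}triphenylphosphonium bromide | [Br-].c1ccccc1[P+](c1ccccc1)(c1ccccc1)C/C=C(\C)/C=C/[C@]1(O)C(C)(C)C[C@H](O[Si](C)(C)C(C)(C)C)C[C@@]1(C)O | intermediate
19 | (2E,4E)-5-[(1S,2R,4S)-4-[(tert-butyldimethylsilyl)oxy]-1,2-dihydroxy-2,6,6-trimethylcyclohexyl]-3-methylpenta-2,4-dien-1-yl acetate | CC(=O)OC/C=C(\C)/C=C/[C@]1(O)C(C)(C)C[C@H](O[Si](C)(C)C(C)(C)C)C[C@@]1(C)O | intermediate
20 | (2E)-3-[(2R,6S,7aR)-6-[(tert-butyldimethylsilyl)oxy]-4,4,7a-trimethyl-2,4,5,6,7,7a-hexahydro-1-benzofuran-2-yl]but-2-en-1-yl acetate | CC(=O)OC/C=C(\C)[C@H]1C=C2C(C)(C)C[C@H](O[Si](C)(C)C(C)(C)C)C[C@@]2(C)O1 | intermediate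
21 | (2E)-3-[(2R,6S,7aR)-6-[(tert-butyldimethylsilyl)oxy]-4,4,7a-trimethyl-2,4,5,6,7,7a-hexahydro-1-benzofuran-2-yl]but-2-en-1-ol | OC/C=C(\C)[C@H]1C=C2C(C)(C)C[C@H](O[Si](C)(C)C(C)(C)C)C[C@@]2(C)O1 | intermediate
22 | (2R,6S,7aR)-2-[(2E)-4-bromobut-2-en-2-yl]-6-[(tert-butyldimethylsilyl)oxy]-4,4,7a-trimethyl-2,4,5,6,7,7a-hexahydro-1-benzofuran | BrC/C=C(\C)[C@H]1C=C2C(C)(C)C[C@H](O[Si](C)(C)C(C)(C)C)C[C@@]2(C)O1 | intermediate (not isolated)
23 | {(2E)-3-[(2R,6S,7aR)-6-[(tert-butyldimethylsilyl)oxy]-4,4,7a-trimethyl-2,4,5,6,7,7a-hexahydro-1-benzofuran-2-yl]but-2-en-1-yl}triphenylphosphonium bromide | [Br-].c1ccccc1[P+](c1ccccc1)(c1ccccc1)C/C=C(\C)[C@H]1C=C2C(C)(C)C[C@H](O[Si](C)(C)C(C)(C)C)C[C@@]2(C)O1 | intermediate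
24 | (2E,4E,6E)-2,7-dimethylocta-2,4,6-trienedial | O=C/C(C)=C/C=C/C=C(C)/C=O | starting material
25 | ylide of 18 (triphenylphosphonium C11 ylide) | c1ccccc1[P+](c1ccccc1)(c1ccccc1)[CH-]/C=C(\C)/C=C/[C@]1(O)C(C)(C)C[C@H](O[Si](C)(C)C(C)(C)C)C[C@@]1(C)O | intermediate (not isolated)
26 | (11Z) isomer of 27 | CC(/C=C\C=C(C)\C=C\[C@]1(O)C(C)(C)C[C@H](O[Si](C)(C)C(C)(C)C)C[C@@]1(C)O)=C\C=C\C=C(C)\C=O | intermediate (not isolated)
27 | (3S,5R,6S)-3-[(tert-butyldimethylsilyl)oxy]-5,6-dihydroxy-5,6-dihydro-12'-apo-β-caroten-12'-al; (2E,4E,6E,8E,10E,12E)-13-[(1S,2R,4S)-4-[(tert-butyldimethylsilyl)oxy]-1,2-dihydroxy-2,6,6-trimethylcyclohexyl]-2,7,11-trimethyltrideca-2,4,6,8,10,12-hexaenal | CC(/C=C/C=C(C)/C=C/[C@]1(O)C(C)(C)C[C@H](O[Si](C)(C)C(C)(C)C)C[C@@]1(C)O)=C\C=C\C=C(C)\C=O | intermediate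
28 | ylide of 23 (triphenylphosphonium C11' ylide) | c1ccccc1[P+](c1ccccc1)(c1ccccc1)[CH-]/C=C(\C)[C@H]1C=C2C(C)(C)C[C@H](O[Si](C)(C)C(C)(C)C)C[C@@]2(C)O1 | intermediate (not isolated)
29 | (11'Z) isomer of 30 | CC(/C=C/C=C(C)/C=C/[C@]1(O)C(C)(C)C[C@H](O[Si](C)(C)C(C)(C)C)C[C@@]1(C)O)=C\C=C\C=C(C)\C=C/C=C(\C)[C@H]1C=C2C(C)(C)C[C@H](O[Si](C)(C)C(C)(C)C)C[C@@]2(C)O1 | intermediate (not isolated)
30 | (3S,5R,6S,3'S,5'R,8'R)-3,3'-bis[(tert-butyldimethylsilyl)oxy]-5',8'-epoxy-5,6,5',8'-tetrahydro-β,β-carotene-5,6-diol | CC(/C=C/C=C(C)/C=C/[C@]1(O)C(C)(C)C[C@H](O[Si](C)(C)C(C)(C)C)C[C@@]1(C)O)=C\C=C\C=C(C)\C=C\C=C(/C)[C@H]1C=C2C(C)(C)C[C@H](O[Si](C)(C)C(C)(C)C)C[C@@]2(C)O1 | intermediate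
31 | (3S,5R,6S,3'S,5'R,8'R)-5',8'-epoxy-5,6,5',8'-tetrahydro-β,β-carotene-3,5,6,3'-tetrol (CNP0210286.4) | CC(/C=C/C=C(C)/C=C/[C@]1(O)C(C)(C)C[C@H](O)C[C@@]1(C)O)=C\C=C\C=C(C)\C=C\C=C(/C)[C@H]1C=C2C(C)(C)C[C@H](O)C[C@@]2(C)O1 | target

## Step count and least certain steps

Total: 19 steps. Longest linear sequence: 17 steps (steps 1–11, 13–16, 18 and 19); the triol salt 18 is reached in 12 steps and both halves share everything up to 16.

**Step 7 (key step).** The most likely failure is reduction without ring closure: the captodatively stabilised ketyl, or the enediolate formed from it, is protonated or couples intermolecularly before it reaches the C5 ketone. Second in likelihood is erosion of the facial selectivity relative to C3 through a boat-like transition state.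

**Step 14.** The closure onto the planar cation may be unselective between the two faces at C8, in particular if the cation becomes free and the ring conformation changes before the oxygen closes. The same cation can also be lost by proton loss, by a pinacol-type 1,2-shift from C5, or by capture of its C10 end by the neighbouring acetate.
The fallback sets out from 7 and returns at 21, using an epoxide as the leaving group at C6; it opens under far milder acid, and the tethered oxygen can migrate across the face it leaves (which by geometry should place C9 trans to the C5 methyl, that is 8R). i-Bu2AlH reduces 7 to the allylic alcohol [(4R)-4-[(tert-butyldimethylsilyl)oxy]-2,6,6-trimethylcyclohex-1-en-1-yl]methanol F1. Sharpless epoxidation (Ti(OiPr)4, D-(−)-diethyl tartrate, t-BuOOH; the tartrate is the one that by the usual facial rule should deliver oxygen anti to the silyloxy group) gives [(1R,4S,6R)-4-[(tert-butyldimethylsilyl)oxy]-2,2,6-trimethyl-7-oxabicyclo[4.1.0]heptan-1-yl]methanol F2. Swern oxidation gives (1S,4S,6R)-4-[(tert-butyldimethylsilyl)oxy]-2,2,6-trimethyl-7-oxabicyclo[4.1.0]heptane-1-carbaldehyde F3. Olefination with 14 as in step 10 gives ethyl (2E,4E)-5-[(1S,4S,6R)-4-[(tert-butyldimethylsilyl)oxy]-2,2,6-trimethyl-7-oxabicyclo[4.1.0]heptan-1-yl]-3-methylpenta-2,4-dienoate F4. i-Bu2AlH gives (2E,4E)-5-[(1S,4S,6R)-4-[(tert-butyldimethylsilyl)oxy]-2,2,6-trimethyl-7-oxabicyclo[4.1.0]heptan-1-yl]-3-methylpenta-2,4-dien-1-ol F5. A trace of pyridinium p-toluenesulfonate in CH2Cl2 at 0 °C should then move the oxygen from C6 to C8 and give 21.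

**Step 10.** Before olefination, the free α,β-dihydroxy aldehyde may undergo base-induced retro-aldol opening of the C5–C6 bond or an α-ketol shift. Addition to the hindered carbonyl is slow, which gives these processes time.
The fallback sets out from 12 and returns at 15 without a new intermediate. The bought salt [(2E)-4-ethoxy-2-methyl-4-oxobut-2-en-1-yl]triphenylphosphonium bromide is heated with 12 in 1,2-epoxybutane. The epoxide takes up HBr, so the phosphorane is formed with no alkoxide or amide base present at any time, and the Wittig reaction should give 15 after chromatography.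

**Step 18.** The γ-alkoxy allylic ylide may fragment by vinylogous β-elimination of the ring oxygen (opening of the dihydrofuran) or lose its configuration at C8' by reversible proton transfer before it meets the aldehyde.
The fallback inverts the polarity of the coupling; it sets out from 21 and 27 and returns at 30. MnO2 in CH2Cl2 oxidises 21 to (2E)-3-[(2R,6S,7aR)-6-[(tert-butyldimethylsilyl)oxy]-4,4,7a-trimethyl-2,4,5,6,7,7a-hexahydro-1-benzofuran-2-yl]but-2-enal F6. NaBH4 in MeOH at 0 °C reduces 27 to (3S,5R,6S)-3-[(tert-butyldimethylsilyl)oxy]-5,6-dihydro-12'-apo-β-carotene-5,6,12'-triol F7. F7 is converted under the neutral conditions of step 12 into the corresponding (12'-apo-β-caroten-12'-yl)triphenylphosphonium bromide F8. The ylide of F8 is preformed with NaN(SiMe3)2 in THF at −78 °C and F6 is added, so that the furanoid fragment is only ever the electrophile. Warming in EtOAc as in step 18 should give 30.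

## Further compounds

F1 | step 14 | [(4R)-4-[(tert-butyldimethylsilyl)oxy]-2,6,6-trimethylcyclohex-1-en-1-yl]methanol | OCC1=C(C)C[C@@H](O[Si](C)(C)C(C)(C)C)CC1(C)C
F2 | step 14 | [(1R,4S,6R)-4-[(tert-butyldimethylsilyl)oxy]-2,2,6-trimethyl-7-oxabicyclo[4.1.0]heptan-1-yl]methanol | OC[C@]12C(C)(C)C[C@H](O[Si](C)(C)C(C)(C)C)C[C@@]1(C)O2
F3 | step 14 | (1S,4S,6R)-4-[(tert-butyldimethylsilyl)oxy]-2,2,6-trimethyl-7-oxabicyclo[4.1.0]heptane-1-carbaldehyde | O=C[C@]12C(C)(C)C[C@H](O[Si](C)(C)C(C)(C)C)C[C@@]1(C)O2
F4 | step 14 | ethyl (2E,4E)-5-[(1S,4S,6R)-4-[(tert-butyldimethylsilyl)oxy]-2,2,6-trimethyl-7-oxabicyclo[4.1.0]heptan-1-yl]-3-methylpenta-2,4-dienoate | CCOC(=O)/C=C(\C)/C=C/[C@]12C(C)(C)C[C@H](O[Si](C)(C)C(C)(C)C)C[C@@]1(C)O2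
F5 | step 14 | (2E,4E)-5-[(1S,4S,6R)-4-[(tert-butyldimethylsilyl)oxy]-2,2,6-trimethyl-7-oxabicyclo[4.1.0]heptan-1-yl]-3-methylpenta-2,4-dien-1-ol | OC/C=C(\C)/C=C/[C@]12C(C)(C)C[C@H](O[Si](C)(C)C(C)(C)C)C[C@@]1(C)O2
F0 | step 10 | none | none
F6 | step 18 | (2E)-3-[(2R,6S,7aR)-6-[(tert-butyldimethylsilyl)oxy]-4,4,7a-trimethyl-2,4,5,6,7,7a-hexahydro-1-benzofuran-2-yl]but-2-enal | O=C/C=C(\C)[C@H]1C=C2C(C)(C)C[C@H](O[Si](C)(C)C(C)(C)C)C[C@@]2(C)O1
F7 | step 18 | (3S,5R,6S)-3-[(tert-butyldimethylsilyl)oxy]-5,6-dihydro-12'-apo-β-carotene-5,6,12'-triol | CC(/C=C/C=C(C)/C=C/[C@]1(O)C(C)(C)C[C@H](O[Si](C)(C)C(C)(C)C)C[C@@]1(C)O)=C\C=C\C=C(C)\CO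
F8 | step 18 | [(3S,5R,6S)-3-[(tert-butyldimethylsilyl)oxy]-5,6-dihydroxy-5,6-dihydro-12'-apo-β-caroten-12'-yl]triphenylphosphonium bromide | CC(/C=C/C=C(C)/C=C/[C@]1(O)C(C)(C)C[C@H](O[Si](C)(C)C(C)(C)C)C[C@@]1(C)O)=C\C=C\C=C(C)\C[P+](c1ccccc1)(c1ccccc1)c1ccccc1.[Br-]
A1 | alternative 1 | (3S,5R,6S,3'S,5'R,6'S)-5',6'-epoxy-5,6,5',6'-tetrahydro-β,β-carotene-3,5,6,3'-tetrol | CC(/C=C/C=C(C)/C=C/[C@]1(O)C(C)(C)C[C@H](O)C[C@@]1(C)O)=C\C=C\C=C(C)\C=C\C=C(/C)\C=C\[C@]12C(C)(C)C[C@H](O)C[C@@]1(C)O2
A2 | alternative 1 | (3S,5R,6S,3'R)-5,6-dihydro-β,β-carotene-3,5,6,3'-tetrol | CC(/C=C/C=C(C)/C=C/[C@]1(O)C(C)(C)C[C@H](O)C[C@@]1(C)O)=C\C=C\C=C(C)\C=C\C=C(/C)\C=C\C1=C(C)C[C@@H](O)CC1(C)C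
A3 | alternative 2 | (2R,6S,7aR)-2-[(2E)-4-[(tert-butyldimethylsilyl)oxy]but-2-en-2-yl]-4,4,7a-trimethyl-2,4,5,6,7,7a-hexahydro-1-benzofuran-6-ol | CC(C)(C)[Si](C)(C)OC/C=C(\C)[C@H]1C=C2C(C)(C)C[C@H](O)C[C@@]2(C)O1
A4 | alternative 2 | (1R,3S)-6-[(3E)-5-[(tert-butyldimethylsilyl)oxy]-3-methylpenta-1,3-dien-1-ylidene]-1,5,5-trimethylcyclohexane-1,3-diol with the (6'S) allene axis | CC(C)(C)[Si](C)(C)OC/C=C(\C)C=[C@]=C1C(C)(C)C[C@H](O)C[C@@]1(C)O
A5 | alternative 3 | [(1R,2R,4R)-1,2,4-trihydroxy-2,6,6-trimethylcyclohexyl]methyl 2,2-dimethylpropanoate | CC(C)(C)C(=O)OC[C@]1(O)C(C)(C)C[C@@H](O)C[C@@]1(C)O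
A6 | alternative 3 | [(4S)-4-hydroxy-2,6,6-trimethylcyclohex-1-en-1-yl]methyl 2,2-dimethylpropanoate | CC(C)(C)C(=O)OCC1=C(C)C[C@H](O)CC1(C)C
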